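## Retrosynthetic overview
- The target is a 5,7-dihydroxy-6-prenyl flavanone whose B ring carries a fused 2,2-dimethylchromene. The (2S) centre comes from a catalytic asymmetric intramolecular oxa-Michael closure of 2′,6′-dihydroxychalcone **7**, used as the last step so that no base, deprotection or other operation follows to racemise the 5-hydroxyflavanone.
- Chalcone **7** comes from Claisen–Schmidt condensation of 3′-prenylphloroacetophenone **3** with chromene aldehyde **6**.
- Ring order: the B-ring pyran is built first (**4** + **5** → **6**), the chalcone is assembled next, and the flavanone C ring closes last. No protecting groups are used.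

Assumptions:
1. The 2,2-dimethylchromene forms at C5 of 2,4-dihydroxybenzaldehyde (linear isomer, major), and the angular isomer is removed by chromatography.
2. Closure through the 6′-OH (remote from the prenyl group) is kinetically favoured over the 2′-OH. This gives the 6-prenyl rather than the 8-prenyl flavanone.
3. The (S)-selective pseudo-enantiomer of the cinchona catalyst is chosen by a quinine/quinidine screen.

## Route

**Step 1**
Reactants: **1** 2′,4′,6′-trihydroxyacetophenone (phloroacetophenone); **2** prenyl bromide
Product: **3** 1-[2,4,6-trihydroxy-3-(3-methylbut-2-en-1-yl)phenyl]ethan-1-one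
Conditions: **1** (2 equiv), **2** (1 equiv), KOH (2.2 equiv), MeOH/H2O, 0 °C to rt, 12 h
Reagents that add atoms: prenyl bromide, CC(C)=CCBr
Why: C-alkylation of the acylphloroglucinol phenoxide (ambident nucleophile) with an allylic bromide. Substrate **1** is C2-symmetric, so mono-C-prenylation gives only the 3′-isomer, and using excess **1** limits over-alkylation. No stereocentre is formed.

**Step 2**
Reactants: **4** 2,4-dihydroxybenzaldehyde; **5** 3-methylbut-2-enal (prenal)
Product: **6** 7-hydroxy-2,2-dimethyl-2H-chromene-6-carbaldehyde
Conditions: **4**, **5** (2 equiv), pyridine, 120 °C, sealed tube, 24 h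
Reagents that add atoms: prenal, CC(C)=CC=O
Why: Phenol–enal condensation gives an o-quinone methide, which undergoes 6π-oxa-electrocyclisation to the 2,2-dimethyl-2H-chromene. The formyl-chelated 2-OH is left untouched and the 4-OH and C5 are annulated.

**Step 3**
Reactants: **3**; **6**
Product: **7** (E)-1-[2,4,6-trihydroxy-3-prenylphenyl]-3-(7-hydroxy-2,2-dimethyl-2H-chromen-6-yl)prop-2-en-1-one
Conditions: KOH (6 equiv), EtOH/H2O, rt, 48 h, N2, dark; then 1 M HCl to pH 4 and chromatography
Reagents that add atoms: none
Why: Claisen–Schmidt (aldol condensation) under excess base. The polyphenoxide protects the chalcone from cyclising in the flask and gives the E-enone; the mildly acidic quench avoids damaging the prenyl and chromene alkenes.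

**Step 4**
Reactants: **7**
Product: **8** (2S)-5,7-dihydroxy-6-prenyl-2-(7-hydroxy-2,2-dimethyl-2H-chromen-6-yl)chroman-4-one (the 2′-OH flavanone numbering of the target SMILES)
Conditions: 10 mol % cinchona-derived bifunctional squaramide catalyst (9-epi-amino-9-deoxy-quinidine squaramide with a 3,5-(CF3)2C6H3 group), toluene/CH2Cl2 (1:1), 25 °C, 72 h, dark
Reagents that add atoms: none (the catalyst is not incorporated; the step is an isomerisation)
Why: Asymmetric intramolecular oxa-Michael (6-endo-trig). The tertiary amine deprotonates and positions the 6′-OH, and the squaramide N–H groups bind the enone carbonyl, so the phenoxide attacks one face of Cβ. This sets C2 as (S), matching [C@@H] in the target (priorities O > aryl > C3 > H). The conditions are neutral and nothing follows, so the centre is not scrambled by retro-Michael opening.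

## Compound list
1 | 2′,4′,6′-trihydroxyacetophenone | CC(=O)c1c(O)cc(O)cc1O | starting material
2 | prenyl bromide (1-bromo-3-methylbut-2-ene) | CC(C)=CCBr | starting material
3 | 1-[2,4,6-trihydroxy-3-(3-methylbut-2-enyl)phenyl]ethanone | CC(=O)c1c(O)cc(O)c(CC=C(C)C)c1O | intermediate
4 | 2,4-dihydroxybenzaldehyde | O=Cc1ccc(O)cc1O | starting material
5 | 3-methylbut-2-enal | CC(C)=CC=O | starting material
6 | 7-hydroxy-2,2-dimethyl-2H-chromene-6-carbaldehyde | O=Cc1cc2C=CC(C)(C)Oc2cc1O | intermediate
7 | (E)-chalcone from 3 and 6 | CC(C)=CCc1c(O)cc(O)c(C(=O)/C=C/c2cc3C=CC(C)(C)Oc3cc2O)c1O | intermediate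
8 | (2S)-5,7-dihydroxy-6-prenyl-2-(7-hydroxy-2,2-dimethyl-2H-chromen-6-yl)chroman-4-one | CC(C)=CCc1c(O)cc2c(c1O)C(=O)C[C@@H](c1cc3c(cc1O)OC(C)(C)C=C3)O2 | target

Atom check: 3 (C13H16O4) + 6 (C12H12O3) − H2O = 7 (C25H26O6), and 7 isomerises to 8 (C25H26O6).

## Totals
Total steps: 4. Longest linear sequence: 3 (1 → 3 → 7 → 8).

## Three steps most likely to fail
1. **Step 4, enantioselective closure.** Risks are modest ee, retro-Michael racemisation of the 5-OH flavanone, and 8-prenyl regioisomer formation.
   Fallback: cyclise **7** to racemic flavanone (NaOAc, EtOH, reflux) and resolve it by preparative chiral SFC/HPLC. Alternatively, use Pd/chiral-ligand asymmetric conjugate arylation of a chromone with an arylboronic acid.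
2. **Step 3, aldol on the free polyphenols.** Yields are likely low because the aldehyde phenoxide is deactivated and oxidation is possible.
   Fallback: protect both partners as MOM ethers (the aldol with MOM ethers is well precedented), run the condensation, then remove all MOM groups under mild acid (HCl/MeOH) to give **7** before the same final step.
3. **Step 1, C-prenylation.** Expect modest yield with O- and di-prenylation by-products.
   Fallback: make **3** by directed ortho-lithiation of the tris-MOM phloroacetophenone at C3′, alkylation with prenyl bromide/CuI, and mild acidic MOM removal.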